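At early times Sunday's flask holds no free catalyst: the catalyst goes in as precatalyst, whose mean life is 1.54 s.

in all of them: starting material 1.5 M; precatalyst 150 mM

| charge | coupling partner | time | remark |
|---|---|---|---|
| Sunday's | 1.35 M | 8.0 s | a closed flask charged with all of it at once and left for 8.0 s |
| Saturday's | 1.35 M (fed, over 6.40 s) | 8.0 s | a stirred flask in which coupling partner is dosed at a steady rate over 6.40 s without added volume, worked up at 8.0 s |
| Monday's | 1.35 M |  | one stirred flow tank at steady state, fed with the mixture as stated, mean residence time 24.0 s |
| Tuesday's | 1.35 M |  | a single well-mixed tank run continuously and read at steady state, 8.0 s in it on average |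

    starting material + free catalyst ⇌ catalyst intermediate A (K1 = 8.5 M⁻¹, k1 = 4.9 M⁻¹ s⁻¹)
    catalyst intermediate A → catalyst intermediate B (k2 = 2.7 s⁻¹)
    coupling partner + catalyst intermediate B ⇌ catalyst intermediate C (K3 = 0.60 M⁻¹, k3 = 81 M⁻¹ s⁻¹)
    catalyst intermediate C → catalyst intermediate D (k4 = 46 s⁻¹)
    catalyst intermediate D → free catalyst + target (k5 = 2.1 s⁻¹)
    precatalyst → free catalyst (k6 = 0.65 s⁻¹)

- the stated concentrations are those of everything mixed, before any reaction; amounts are the same in each set-up
- the feed brings no volume worth counting
- run time (Sunday's): 8.0 s

1. the set-up with the highest amount of target at the outlet or at the end, in percent of the starting material put in ("none" if the first two lie within 2 percentage points) (Sunday's / Saturday's / Monday's / Tuesday's / none)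
2. amount of target at the outlet or at the end, in percent of the starting material put in, Sunday's
3. amount of target at the outlet or at the end, in percent of the starting material put in, Saturday's
4. amount of target at the outlet or at the end, in percent of the starting material put in, Monday's
5. amount of target at the outlet or at the end, in percent of the starting material put in, Tuesday's

So a catalyst's working time is its time in the flask less that 1.54 s. But how much does one catalyst do in that time? Catalyst intermediate A lasts 0.370 s on average and catalyst intermediate D 0.476 s. These lie close to an even split, so I add them and name neither as the rate-limiting step. Catalyst intermediate C adds 0.0217 s. The two binding steps, each stretched by its back step, add 0.165 s and 0.0360 s at the charged concentrations. The mean time one catalyst needs for one round at given concentrations is the turnover time, here 1.07 s.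

The coupling partner is the limiting reagent, 1.35 M against 1.5 M, so the ceiling is 90.0% of the starting material, or 9.00 turns per catalyst. Sunday's working time allows 6.04 turns, fewer than that, which is 60.4%. I hold this as an upper figure, since the binding waits grow as the concentrations fall. Saturday's dose of 0.211 M s⁻¹ runs faster than the 0.140 M s⁻¹ the catalyst takes, so I place Saturday's near Sunday's. Monday's allows 21.0 turns on average, more than the ceiling needs, so I expect Monday's to be best.

The forecast gives 52% (48% to 56%) for Sunday's, 50% (45% to 54%) for Saturday's, 81% (77% to 85%) for Monday's and 48% (44% to 52%) for Tuesday's. It chooses Monday's, “which makes it the clear winner despite running at low reactant levels”.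

The simulation gives 52.1%, 49.9%, 82.1% and 48.3% in that order, so the best is Monday's.

Read from the target made, Sunday's catalyst takes 1.24 s per turn, longer than the turnover time of 1.07 s. Monday's catalyst takes 2.74 s per turn, longer than Sunday's, and at Monday's outlet, bound forms counted, 0.269 M of starting material and 0.119 M of coupling partner remain, so that the turnover time reckoned at these totals is 2.20 s.

All constants are invented; what happens was integrated by code.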